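The constants were drawn at random within sensible limits; the rest is arithmetic.

Start from a ratio, the catalyst charged over the substrate lost at the point asked about. In this flask it is 1.00, so the look falls when each catalyst has had about one substrate's worth to take up.

substrate 0.73 M; reagent 0.700 equiv; free catalyst 10 mol%

    reagent + free catalyst ⇌ catalyst intermediate A (K1 = 2.6 L mol⁻¹, k1 = 120 L mol⁻¹ h⁻¹)
    catalyst intermediate A → released group + catalyst intermediate B (k2 = 77 h⁻¹)
    substrate + catalyst intermediate B → catalyst intermediate C (k3 = 9.4 L mol⁻¹ h⁻¹)
    catalyst intermediate C → free catalyst + product (k4 = 0.55 h⁻¹)
    substrate + released group ⇌ idle adduct, settled at all times (K5 = 0.50 L mol⁻¹)

1. the form that holds most of the catalyst when 10 % of the substrate are converted (free catalyst / catalyst intermediate C / catalyst intermediate B / catalyst intermediate A)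
2. its share of the catalyst then

- amounts and yields of released group count idle adduct too
- charge of substrate (flask): 0.73 M

Two chemists dispute this flask. The first thinks in time constants: a catalyst sits in catalyst intermediate C for about 1.82 h, much longer than the 0.146 h that catalyst intermediate B waits for substrate at [substrate] as charged. So catalyst intermediate C, the resting state, should hold most of the catalyst, and by a wide margin.

The second view is my own reckoning, and it follows the lost substrate instead. Each catalyst that gets through the release step frees one released group. The balance constant 0.50 L mol⁻¹ times [substrate] gives the odds of that group being bound rather than free. At [substrate] of 0.657 M those odds become a chance of 24.7 %, which I call the bound chance. Substrate in idle adduct counts as lost, so the loss at this point splits between catalyst intermediate C and idle adduct. With each catalyst taken as through the release step once, that leaves catalyst intermediate C about 75.3 % of the catalyst, less whatever has already left as product, and the balance in catalyst intermediate B, catalyst intermediate A and free catalyst.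

The forecast stands nearer the first view: catalyst intermediate C at 87 %, with a range of 82 % to 91 %, since in its words “the catalyst piles up there”. My number is lower than the forecast's.

The simulation reaches this conversion at 0.252 h, with catalyst intermediate C holding 69.2 % of the catalyst and catalyst intermediate B holding 29.2 %. The form was right, but the share lies 18 percentage points below the forecast and 6.1 points below my number. The first view has its region later: at 2.50 h this flask holds 88.3 % in catalyst intermediate C.

With the joining of substrate and released group taken out of the run, the rate at this conversion is 1.23 times the actual one. The rate of making product is 0.55 h⁻¹ times [catalyst intermediate C], so that multiple corresponds to 85.1 % in catalyst intermediate C with nothing bound, against 69.2 % with a bound chance of 24.7 %. The same joining is why the rate at this conversion does not rise with the free catalyst charged: the apparent order in free catalyst is −0.090 with it and 0.53 without it.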